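**Plan**

Numbering is that of the cembrane skeleton: ring carbons C1–C14 (C1 and C2 are shared with the lactone; O on C2, OAc on C9), C15 the α-carbon, C16 the lactone carbonyl carbon, C17 the exocyclic methylene carbon.
Retrosynthetic cuts, in order: lactone carbonyl level and C9 acetate (last), C13–C14 (14-membered ring), C15–C1 (five-membered ring O–C16–C15–C1–C2), C1–C2 (alkyne addition to a C2 enal) and C9–C10 (vinylogous aldol), leaving geranyl acetate, methyl tiglate, trimethylsilylacetylene and methoxyallene.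
Forward order: linear C2–C13 triene, then the C1=C14 vinyl sulfone, then the oxolane ring by radical closure (step 11), then the carbocycle by sulfone alkylation (step 14), then sulfone removal, acetate, and oxidation to the lactone.
Enabling feature: the oxygen on C2 can carry a 2-bromoallyl acetal, which places a C15 vinyl radical in a 5-exo relation to C1. C1 is made the β-carbon of a vinyl sulfone whose sulfone sits on C14, the carbon that must later bond to C13; the acetal already holds C16 and the C15=C17 methylene.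
Stereochemistry: C9 from a catalyst-controlled vinylogous Mukaiyama aldol, C2 from a catalyst-controlled alkynylation, C1 relayed from C2 in the radical closure (trans); the three E-alkenes come from geranyl acetate and the tiglate unit.

Key step: step 11

Remark: the ligand antipodes named in steps 3 and 7 are those expected to give Re-face addition at C9 and at C2; if either sense should prove opposite, the mirror-image ligand is used.

**Route**

Step 1
Reactants: 1 geranyl acetate
Product: 3 (2E,6E)-3,7-dimethyl-8-oxoocta-2,6-dien-1-yl acetate, via allylic alcohol 2 (not isolated)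
Conditions: SeO2 (cat.), t-BuOOH, salicylic acid (cat.), CH2Cl2, rt; filter; then MnO2, CH2Cl2, rt
Reagents that add atoms: tert-butyl hydroperoxide, CC(C)(C)OO
Why: Riley allylic oxidation attacks the E-methyl group of the terminal trisubstituted alkene (the other alkene is deactivated by the allylic acetate), and MnO2 then takes the primary allylic alcohol to the E-enal without touching the ester.

Step 2
Reactants: 4 methyl tiglate
Product: 6 tert-butyl[(1-methoxy-2-methylbuta-1,3-dien-1-yl)oxy]dimethylsilane, via lithium dienolate 5 (not isolated)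
Conditions: LiN(i-Pr)2, THF, −78 °C; then t-BuMe2SiCl, DMPU, −78 °C to rt
Reagents that add atoms: tert-butylchlorodimethylsilane, CC(C)(C)[Si](C)(C)Cl
Why: The tiglate has no α-hydrogen, so kinetic γ-deprotonation and O-silylation of the extended enolate should give the silyl dienol ether needed for a vinylogous Mukaiyama aldol reaction.

Step 3
Reactants: 3 (2E,6E)-3,7-dimethyl-8-oxoocta-2,6-dien-1-yl acetate; 6 tert-butyl[(1-methoxy-2-methylbuta-1,3-dien-1-yl)oxy]dimethylsilane
Product: 7 methyl (2E,5R,6E,10E)-12-acetoxy-5-hydroxy-2,6,10-trimethyldodeca-2,6,10-trienoate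
Conditions: SiCl4, (R,R)-binaphthyldiamine-derived bisphosphoramide (cat.), i-Pr2NEt (cat.), CH2Cl2, −78 °C; aq. KF/NaHCO3 work-up
Reagents that add atoms: none
Why: In this Lewis-base-catalysed vinylogous Mukaiyama aldol reaction the chiral trichlorosilyl cation activates only the aldehyde, the dienolate adds through its γ-carbon, the catalyst directs attack to the Re face of C9 (9R in cembrane numbering), and the open transition state should give the E-enoate.

Step 4
Reactants: 7 methyl (2E,5R,6E,10E)-12-acetoxy-5-hydroxy-2,6,10-trimethyldodeca-2,6,10-trienoate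
Product: 8 methyl (2E,5R,6E,10E)-12-acetoxy-5-(tert-butyldimethylsilyloxy)-2,6,10-trimethyldodeca-2,6,10-trienoate
Conditions: t-BuMe2SiOTf, 2,6-lutidine, CH2Cl2, −78 to 0 °C
Reagents that add atoms: tert-butyldimethylsilyl triflate, CC(C)(C)[Si](C)(C)OS(=O)(=O)C(F)(F)F
Why: Silyl triflate with lutidine silylates the hindered secondary allylic alcohol without touching the stereocentre or the esters.

Step 5
Reactants: 8 methyl (2E,5R,6E,10E)-12-acetoxy-5-(tert-butyldimethylsilyloxy)-2,6,10-trimethyldodeca-2,6,10-trienoate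
Product: 9 methyl (2E,5R,6E,10E)-5-(tert-butyldimethylsilyloxy)-12-hydroxy-2,6,10-trimethyldodeca-2,6,10-trienoate
Conditions: K2CO3 (cat.), MeOH, 0 °C to rt
Reagents that add atoms: none
Why: Carbonate-catalysed methanolysis removes the primary acetate, while the hindered conjugated methyl ester can only exchange methoxide for methoxide and the silyl ether is stable.

Step 6
Reactants: 9 methyl (2E,5R,6E,10E)-5-(tert-butyldimethylsilyloxy)-12-hydroxy-2,6,10-trimethyldodeca-2,6,10-trienoate
Product: 10 methyl (2E,5R,6E,10E)-5-(tert-butyldimethylsilyloxy)-2,6,10-trimethyl-12-oxododeca-2,6,10-trienoate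
Conditions: MnO2, CH2Cl2, rt
Reagents that add atoms: none
Why: MnO2 oxidises only the primary allylic alcohol and should give the E-enal at C2 without isomerisation.

Step 7
Reactants: 10 methyl (2E,5R,6E,10E)-5-(tert-butyldimethylsilyloxy)-2,6,10-trimethyl-12-oxododeca-2,6,10-trienoate; 11 trimethylsilylacetylene
Product: 13 methyl (2E,5R,6E,10E,12S)-5-(tert-butyldimethylsilyloxy)-12-hydroxy-2,6,10-trimethyltetradeca-2,6,10-trien-13-ynoate, via silylalkyne 12 (not isolated)
Conditions: Me2Zn, (R,R)-ProPhenol ligand (cat.), Ph3PO (cat.), toluene, 4 °C; aq. NH4Cl work-up; then K2CO3, MeOH, rt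
Reagents that add atoms: none
Why: In this catalytic asymmetric alkynylation of an α,β-unsaturated aldehyde the dinuclear zinc alkynylide adds to the Re face of the enal to set 2S (cembrane numbering), and methanolysis of the C–Si bond then frees the terminal alkyne while ester and silyl ether stay intact.

Step 8
Reactants: 13 methyl (2E,5R,6E,10E,12S)-5-(tert-butyldimethylsilyloxy)-12-hydroxy-2,6,10-trimethyltetradeca-2,6,10-trien-13-ynoate
Product: 15 methyl (2E,5R,6E,10E,12S,13E)-5-(tert-butyldimethylsilyloxy)-12-hydroxy-14-iodo-2,6,10-trimethyltetradeca-2,6,10,13-tetraenoate, via alkenylzirconocene 14 (not isolated)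
Conditions: Cp2Zr(H)Cl (2.3 equiv), THF, 0 °C to rt; then I2, −20 °C
Reagents that add atoms: iodine, II
Why: In this hydrozirconation–iodination the first equivalent of hydride is spent on the hydroxyl, syn-hydrozirconation places zirconium on the terminal carbon C14, and iodinolysis with retention should give the E-iodoalkene.

Step 9
Reactants: 15 methyl (2E,5R,6E,10E,12S,13E)-5-(tert-butyldimethylsilyloxy)-12-hydroxy-14-iodo-2,6,10-trimethyltetradeca-2,6,10,13-tetraenoate
Product: 16 methyl (2E,5R,6E,10E,12S,13E)-5-(tert-butyldimethylsilyloxy)-12-hydroxy-2,6,10-trimethyl-14-(phenylsulfonyl)tetradeca-2,6,10,13-tetraenoate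
Conditions: PhSO2Na, CuI (cat.), L-proline (cat.), NaOH (cat.), DMSO, 80 °C
Reagents that add atoms: sodium benzenesulfinate, [Na+].[O-]S(=O)c1ccccc1
Why: Copper-catalysed Ullmann-type coupling of an alkenyl iodide with a sulfinate salt proceeds with retention of the E-geometry and turns C1=C14 into an electron-poor alkene with the sulfone on C14.

Step 10
Reactants: 16 methyl (2E,5R,6E,10E,12S,13E)-5-(tert-butyldimethylsilyloxy)-12-hydroxy-2,6,10-trimethyl-14-(phenylsulfonyl)tetradeca-2,6,10,13-tetraenoate; 17 methoxyallene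
Product: 18 methyl (2E,5R,6E,10E,12S,13E)-12-[(2-bromo-1-methoxyprop-2-en-1-yl)oxy]-5-(tert-butyldimethylsilyloxy)-2,6,10-trimethyl-14-(phenylsulfonyl)tetradeca-2,6,10,13-tetraenoate (both acetal epimers)
Conditions: NBS, CH2Cl2, −40 to 0 °C
Reagents that add atoms: N-bromosuccinimide, O=C1CCC(=O)N1Br
Why: In this haloacetalisation of the Ueno–Stork type NBS brominates the central carbon of the electron-rich alkoxyallene and the oxocarbenium ion is trapped by the C2 hydroxyl, which should be far faster than bromination of the trisubstituted alkenes.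

Step 11
Reactants: 18 methyl (2E,5R,6E,10E,12S,13E)-12-[(2-bromo-1-methoxyprop-2-en-1-yl)oxy]-5-(tert-butyldimethylsilyloxy)-2,6,10-trimethyl-14-(phenylsulfonyl)tetradeca-2,6,10,13-tetraenoate
Product: 19 methyl (2E,5R,6E,10E)-5-(tert-butyldimethylsilyloxy)-11-[(2S,3R)-5-methoxy-4-methylidene-3-(phenylsulfonylmethyl)oxolan-2-yl]-2,6,10-trimethylundeca-2,6,10-trienoate (both acetal epimers)
Conditions: Bu3SnH and AIBN added over 6 h, benzene (0.01 M), 80 °C
Reagents that add atoms: none
Why: The Bu3Sn radical abstracts the vinylic bromine, the σ-vinyl radical at C15 adds to C1 (the β-carbon of the vinyl sulfone), and the α-sulfonyl radical at C14 is quenched by Bu3SnH. The closest known reaction type is the Ueno–Stork haloacetal radical cyclisation in its 2-bromoallyl acetal form, which delivers 3-methylidene-2-alkoxyoxolanes. The oxolane (O, C16, C15, C1, C2) closes in the 5-exo-trig mode. The new centre C1 is set by C2 through a chair-like Beckwith–Houk transition state in which the C2 alkenyl chain is pseudo-equatorial and the E-alkene avoids allylic strain, so that C14 should end up trans to C3 (1R from 2S), while the acetal carbon stays a mixture that is erased in step 18. The step needs site selectivity for C1 over C3 of the C3=C4 alkene, which is also in a 5-exo relation, and this is secured by the polarity match between the nucleophilic vinyl radical and the sulfone-activated C1=C14 alkene together with the lower substitution at C1. Slow addition of the tin hydride keeps direct reduction of the vinyl radical in check.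

Step 12
Reactants: 19 methyl (2E,5R,6E,10E)-5-(tert-butyldimethylsilyloxy)-11-[(2S,3R)-5-methoxy-4-methylidene-3-(phenylsulfonylmethyl)oxolan-2-yl]-2,6,10-trimethylundeca-2,6,10-trienoate
Product: 20 (2E,5R,6E,10E)-5-(tert-butyldimethylsilyloxy)-11-[(2S,3R)-5-methoxy-4-methylidene-3-(phenylsulfonylmethyl)oxolan-2-yl]-2,6,10-trimethylundeca-2,6,10-trien-1-ol
Conditions: i-Bu2AlH, CH2Cl2, −78 °C; aq. potassium sodium tartrate work-up
Reagents that add atoms: none
Why: i-Bu2AlH reduces the conjugated methyl ester to the E-allylic alcohol at low temperature, while sulfone, mixed acetal and silyl ether are inert.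

Step 13
Reactants: 20 (2E,5R,6E,10E)-5-(tert-butyldimethylsilyloxy)-11-[(2S,3R)-5-methoxy-4-methylidene-3-(phenylsulfonylmethyl)oxolan-2-yl]-2,6,10-trimethylundeca-2,6,10-trien-1-ol
Product: 21 (2S,3R)-2-[(1E,5E,7R,9E)-11-bromo-7-(tert-butyldimethylsilyloxy)-2,6,10-trimethylundeca-1,5,9-trien-1-yl]-5-methoxy-4-methylidene-3-(phenylsulfonylmethyl)oxolane
Conditions: CBr4, PPh3, 2,6-lutidine, CH2Cl2, 0 °C
Reagents that add atoms: carbon tetrabromide, BrC(Br)(Br)Br
Why: Appel bromination converts the primary allylic alcohol into the bromide by SN2 displacement of the oxyphosphonium ion without allylic transposition, and the lutidine buffer protects the acetal.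

Step 14
Reactants: 21 (2S,3R)-2-[(1E,5E,7R,9E)-11-bromo-7-(tert-butyldimethylsilyloxy)-2,6,10-trimethylundeca-1,5,9-trien-1-yl]-5-methoxy-4-methylidene-3-(phenylsulfonylmethyl)oxolane
Product: 23 (3aR,6E,9R,10E,14E,15aS)-9-(tert-butyldimethylsilyloxy)-2-methoxy-6,10,14-trimethyl-3-methylidene-4-(phenylsulfonyl)-2,3,3a,4,5,8,9,12,13,15a-decahydrocyclotetradeca[b]furan (epimers at C2 and C4), via lithiated sulfone 22 (not isolated)
Conditions: 21 added over 8 h to LiN(i-Pr)2, THF (final 0.002 M), −78 °C, then to −20 °C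
Reagents that add atoms: none
Why: The α-sulfonyl carbanion at C14 displaces the primary allylic bromide at C13 intramolecularly (SN2, 14-membered ring, high dilution), a sulfone-carbanion macrocyclisation of the kind used for cembranoid carbocycles, and the new centre at C14 is removed in the next step.

Step 15
Reactants: 23 (3aR,6E,9R,10E,14E,15aS)-9-(tert-butyldimethylsilyloxy)-2-methoxy-6,10,14-trimethyl-3-methylidene-4-(phenylsulfonyl)-2,3,3a,4,5,8,9,12,13,15a-decahydrocyclotetradeca[b]furan
Product: 24 (3aR,6E,9R,10E,14E,15aS)-9-(tert-butyldimethylsilyloxy)-2-methoxy-6,10,14-trimethyl-3-methylidene-2,3,3a,4,5,8,9,12,13,15a-decahydrocyclotetradeca[b]furan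
Conditions: 6% Na(Hg), Na2HPO4, MeOH–THF, −20 °C
Reagents that add atoms: none
Why: Single-electron reduction by sodium amalgam cleaves the C–S bond (reductive desulfonylation), which removes the helper group and the C14 centre and should leave alkenes, acetal and silyl ether untouched.

Step 16
Reactants: 24 (3aR,6E,9R,10E,14E,15aS)-9-(tert-butyldimethylsilyloxy)-2-methoxy-6,10,14-trimethyl-3-methylidene-2,3,3a,4,5,8,9,12,13,15a-decahydrocyclotetradeca[b]furan
Product: 25 (3aR,6E,9R,10E,14E,15aS)-2-methoxy-6,10,14-trimethyl-3-methylidene-2,3,3a,4,5,8,9,12,13,15a-decahydrocyclotetradeca[b]furan-9-ol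
Conditions: Bu4NF, THF, 0 °C to rt
Reagents that add atoms: none
Why: Fluoride cleaves the silyl ether while the lactone is still masked as a base-stable acetal, so no conjugate acceptor is exposed to fluoride.

Step 17
Reactants: 25 (3aR,6E,9R,10E,14E,15aS)-2-methoxy-6,10,14-trimethyl-3-methylidene-2,3,3a,4,5,8,9,12,13,15a-decahydrocyclotetradeca[b]furan-9-ol
Product: 26 (3aR,6E,9R,10E,14E,15aS)-2-methoxy-6,10,14-trimethyl-3-methylidene-2,3,3a,4,5,8,9,12,13,15a-decahydrocyclotetradeca[b]furan-9-yl acetate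
Conditions: Ac2O, pyridine, DMAP (cat.), CH2Cl2, rt
Reagents that add atoms: acetic anhydride, CC(=O)OC(C)=O
Why: DMAP-catalysed acylation of the secondary allylic alcohol proceeds with retention at C9 and installs the acetate before any base-sensitive lactone is present.

Step 18
Reactants: 26 (3aR,6E,9R,10E,14E,15aS)-2-methoxy-6,10,14-trimethyl-3-methylidene-2,3,3a,4,5,8,9,12,13,15a-decahydrocyclotetradeca[b]furan-9-yl acetate
Product: 28 (3aR,6E,9R,10E,14E,15aS)-6,10,14-trimethyl-3-methylidene-2-oxo-2,3,3a,4,5,8,9,12,13,15a-decahydrocyclotetradeca[b]furan-9-yl acetate (the target), via lactol 27 (not isolated)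
Conditions: CrO3, aq. H2SO4, acetone, 0 °C
Reagents that add atoms: water, O
Why: In this Jones oxidation of a cyclic acetal, aqueous acid opens the methyl acetal to the lactol and hexavalent chromium oxidises it to the γ-lactone with the exocyclic alkene now conjugated, while acetate and trisubstituted alkenes should survive the short, cold exposure.

**Compound list**

1 | geranyl acetate | CC(=O)OC/C=C(\C)CCC=C(C)C | starting material
2 | (2E,6E)-8-hydroxy-3,7-dimethylocta-2,6-dien-1-yl acetate | CC(=O)OC/C=C(\C)CC/C=C(\C)CO | intermediate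
3 | (2E,6E)-3,7-dimethyl-8-oxoocta-2,6-dien-1-yl acetate | CC(=O)OC/C=C(\C)CC/C=C(\C)C=O | intermediate
4 | methyl tiglate | C/C=C(\C)C(=O)OC | starting material
5 | lithium 1-methoxy-2-methylbuta-1,3-dien-1-olate | [Li+].[O-]C(OC)=C(C)C=C | intermediate
6 | tert-butyl[(1-methoxy-2-methylbuta-1,3-dien-1-yl)oxy]dimethylsilane | C=CC(C)=C(OC)O[Si](C)(C)C(C)(C)C | intermediate
7 | methyl (2E,5R,6E,10E)-12-acetoxy-5-hydroxy-2,6,10-trimethyldodeca-2,6,10-trienoate | CC(=O)OC/C=C(\C)CC/C=C(\C)[C@H](O)C/C=C(\C)C(=O)OC | intermediate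
8 | methyl (2E,5R,6E,10E)-12-acetoxy-5-(tert-butyldimethylsilyloxy)-2,6,10-trimethyldodeca-2,6,10-trienoate | CC(=O)OC/C=C(\C)CC/C=C(\C)[C@H](O[Si](C)(C)C(C)(C)C)C/C=C(\C)C(=O)OC | intermediate
9 | methyl (2E,5R,6E,10E)-5-(tert-butyldimethylsilyloxy)-12-hydroxy-2,6,10-trimethyldodeca-2,6,10-trienoate | OC/C=C(\C)CC/C=C(\C)[C@H](O[Si](C)(C)C(C)(C)C)C/C=C(\C)C(=O)OC | intermediate
10 | methyl (2E,5R,6E,10E)-5-(tert-butyldimethylsilyloxy)-2,6,10-trimethyl-12-oxododeca-2,6,10-trienoate | O=C/C=C(\C)CC/C=C(\C)[C@H](O[Si](C)(C)C(C)(C)C)C/C=C(\C)C(=O)OC | intermediate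
11 | trimethylsilylacetylene | C#C[Si](C)(C)C | starting material
12 | methyl (2E,5R,6E,10E,12S)-5-(tert-butyldimethylsilyloxy)-12-hydroxy-2,6,10-trimethyl-14-(trimethylsilyl)tetradeca-2,6,10-trien-13-ynoate | O[C@H](C#C[Si](C)(C)C)/C=C(\C)CC/C=C(\C)[C@H](O[Si](C)(C)C(C)(C)C)C/C=C(\C)C(=O)OC | intermediate
13 | methyl (2E,5R,6E,10E,12S)-5-(tert-butyldimethylsilyloxy)-12-hydroxy-2,6,10-trimethyltetradeca-2,6,10-trien-13-ynoate | O[C@H](C#C)/C=C(\C)CC/C=C(\C)[C@H](O[Si](C)(C)C(C)(C)C)C/C=C(\C)C(=O)OC | intermediate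
14 | (E)-alkenylzirconocene chloride of 13 (zirconium on C14, the C2 oxygen bound to a second Cp2ZrCl unit) | Cl[Zr](O[C@H](/C=C/[Zr](Cl)(C1C=CC=C1)C1C=CC=C1)/C=C(\C)CC/C=C(\C)[C@H](O[Si](C)(C)C(C)(C)C)C/C=C(\C)C(=O)OC)(C1C=CC=C1)C1C=CC=C1 | intermediate
15 | methyl (2E,5R,6E,10E,12S,13E)-5-(tert-butyldimethylsilyloxy)-12-hydroxy-14-iodo-2,6,10-trimethyltetradeca-2,6,10,13-tetraenoate | O[C@H](/C=C/I)/C=C(\C)CC/C=C(\C)[C@H](O[Si](C)(C)C(C)(C)C)C/C=C(\C)C(=O)OC | intermediate
16 | methyl (2E,5R,6E,10E,12S,13E)-5-(tert-butyldimethylsilyloxy)-12-hydroxy-2,6,10-trimethyl-14-(phenylsulfonyl)tetradeca-2,6,10,13-tetraenoate | O[C@H](/C=C/S(=O)(=O)c1ccccc1)/C=C(\C)CC/C=C(\C)[C@H](O[Si](C)(C)C(C)(C)C)C/C=C(\C)C(=O)OC | intermediate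
17 | methoxyallene (1-methoxypropa-1,2-diene) | COC=C=C | starting material
18 | methyl (2E,5R,6E,10E,12S,13E)-12-[(2-bromo-1-methoxyprop-2-en-1-yl)oxy]-5-(tert-butyldimethylsilyloxy)-2,6,10-trimethyl-14-(phenylsulfonyl)tetradeca-2,6,10,13-tetraenoate (acetal epimers) | COC(C(Br)=C)O[C@H](/C=C/S(=O)(=O)c1ccccc1)/C=C(\C)CC/C=C(\C)[C@H](O[Si](C)(C)C(C)(C)C)C/C=C(\C)C(=O)OC | intermediate
19 | methyl (2E,5R,6E,10E)-5-(tert-butyldimethylsilyloxy)-11-[(2S,3R)-5-methoxy-4-methylidene-3-(phenylsulfonylmethyl)oxolan-2-yl]-2,6,10-trimethylundeca-2,6,10-trienoate (acetal epimers; ring substituents trans) | C=C1C(OC)O[C@@H](/C=C(\C)CC/C=C(\C)[C@H](O[Si](C)(C)C(C)(C)C)C/C=C(\C)C(=O)OC)[C@@H]1CS(=O)(=O)c1ccccc1 | intermediate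
20 | (2E,5R,6E,10E)-5-(tert-butyldimethylsilyloxy)-11-[(2S,3R)-5-methoxy-4-methylidene-3-(phenylsulfonylmethyl)oxolan-2-yl]-2,6,10-trimethylundeca-2,6,10-trien-1-ol | C=C1C(OC)O[C@@H](/C=C(\C)CC/C=C(\C)[C@H](O[Si](C)(C)C(C)(C)C)C/C=C(\C)CO)[C@@H]1CS(=O)(=O)c1ccccc1 | intermediate
21 | (2S,3R)-2-[(1E,5E,7R,9E)-11-bromo-7-(tert-butyldimethylsilyloxy)-2,6,10-trimethylundeca-1,5,9-trien-1-yl]-5-methoxy-4-methylidene-3-(phenylsulfonylmethyl)oxolane | C=C1C(OC)O[C@@H](/C=C(\C)CC/C=C(\C)[C@H](O[Si](C)(C)C(C)(C)C)C/C=C(\C)CBr)[C@@H]1CS(=O)(=O)c1ccccc1 | intermediate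
22 | α-lithio derivative of 21 (lithium on the sulfonyl-bearing carbon C14) | C=C1C(OC)O[C@@H](/C=C(\C)CC/C=C(\C)[C@H](O[Si](C)(C)C(C)(C)C)C/C=C(\C)CBr)[C@@H]1C([Li])S(=O)(=O)c1ccccc1 | intermediate
23 | (3aR,6E,9R,10E,14E,15aS)-9-(tert-butyldimethylsilyloxy)-2-methoxy-6,10,14-trimethyl-3-methylidene-4-(phenylsulfonyl)-2,3,3a,4,5,8,9,12,13,15a-decahydrocyclotetradeca[b]furan (epimers at C2 and C4) | C=C1C(OC)O[C@H]2/C=C(\C)CC/C=C(\C)[C@H](O[Si](C)(C)C(C)(C)C)C/C=C(\C)CC(S(=O)(=O)c3ccccc3)[C@H]12 | intermediate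
24 | (3aR,6E,9R,10E,14E,15aS)-9-(tert-butyldimethylsilyloxy)-2-methoxy-6,10,14-trimethyl-3-methylidene-2,3,3a,4,5,8,9,12,13,15a-decahydrocyclotetradeca[b]furan | C=C1C(OC)O[C@H]2/C=C(\C)CC/C=C(\C)[C@H](O[Si](C)(C)C(C)(C)C)C/C=C(\C)CC[C@H]12 | intermediate
25 | (3aR,6E,9R,10E,14E,15aS)-2-methoxy-6,10,14-trimethyl-3-methylidene-2,3,3a,4,5,8,9,12,13,15a-decahydrocyclotetradeca[b]furan-9-ol | C=C1C(OC)O[C@H]2/C=C(\C)CC/C=C(\C)[C@H](O)C/C=C(\C)CC[C@H]12 | intermediate
26 | (3aR,6E,9R,10E,14E,15aS)-2-methoxy-6,10,14-trimethyl-3-methylidene-2,3,3a,4,5,8,9,12,13,15a-decahydrocyclotetradeca[b]furan-9-yl acetate | C=C1C(OC)O[C@H]2/C=C(\C)CC/C=C(\C)[C@H](OC(C)=O)C/C=C(\C)CC[C@H]12 | intermediate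
27 | (3aR,6E,9R,10E,14E,15aS)-2-hydroxy-6,10,14-trimethyl-3-methylidene-2,3,3a,4,5,8,9,12,13,15a-decahydrocyclotetradeca[b]furan-9-yl acetate (lactol) | C=C1C(O)O[C@H]2/C=C(\C)CC/C=C(\C)[C@H](OC(C)=O)C/C=C(\C)CC[C@H]12 | intermediate
28 | (3aR,6E,9R,10E,14E,15aS)-6,10,14-trimethyl-3-methylidene-2-oxo-2,3,3a,4,5,8,9,12,13,15a-decahydrocyclotetradeca[b]furan-9-yl acetate | C=C1C(=O)O[C@H]2/C=C(\C)CC/C=C(\C)[C@H](OC(C)=O)C/C=C(\C)CC[C@H]12 | target

**Step count and risks**

Total step count: 18. Longest linear sequence: 17 steps (geranyl acetate 1 to target 28 through steps 1 and 3–18); step 2 prepares the dienolate partner 6.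

The three steps most likely to fail:

Step 11 (radical ring closure). What may go wrong: competing 5-exo attack of the vinyl radical on the trisubstituted C3=C4 alkene, hydrogen transfer to the vinyl radical before it cyclises, or weak trans control at C1. Fallback: set out from bromide 18 and close the same C15–C1 bond by an organonickel conjugate cyclisation instead of a radical one (Ni(cod)2, Et3N, MeCN–DMF, rt, aqueous quench). Zerovalent nickel inserts into the C15–Br bond, the alkenylnickel species adds 5-exo to the less substituted, electron-poor C1=C14 alkene, which it should prefer far more strongly than a radical does, and the α-sulfonyl alkylnickel intermediate is protonated. This should return oxolane 19 directly, so the fallback makes no compound outside the list (F0).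

Step 14 (macrocyclisation). What may go wrong: intermolecular alkylation outrunning ring closure, or base-induced elimination at the allylic bromide. Fallback: close the same C13–C14 bond before the oxolane exists, as an alkyne alkylation, setting out from alkynol 13. i-Bu2AlH (CH2Cl2, −78 °C) reduces the ester to the propargylic/allylic diol F1. MsCl, LiCl and 2,4,6-collidine (DMF, 0 °C) convert only the primary allylic hydroxyl into the allylic chloride F2. CuI, Cs2CO3 and NaI in DMF at high dilution join the terminal alkyne to the allylic chloride (copper acetylide SN2 alkylation) to give the 14-membered cyclic 1,4-enyne F3. NaAlH2(OCH2CH2OMe)2 in THF followed by I2 (hydroxyl-directed trans-hydroalumination, iodine on C14) gives the cyclic Z-iodoalkenol F4. PhSO2Na with CuI and L-proline in DMSO gives the cyclic vinyl sulfone F5. NBS and methoxyallene 17 give the cyclic bromoallyl acetal F6. Bu3SnH/AIBN then closes the oxolane onto C1 and should deliver macrocyclic sulfone 23, where the route is rejoined.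

Step 18 (acetal to lactone). What may go wrong: acid-promoted allylic transposition of the methylidene acetal, or hydrolysis of the allylic acetate before oxidation is complete. Fallback: separate hydrolysis from oxidation and avoid hexavalent chromium in acid. Set out from acetal 26, hydrolyse with pyridinium p-toluenesulfonate in wet acetone to isolate lactol 27, then oxidise the allylic lactol under neutral conditions with MnO2 in CH2Cl2 (or Ag2CO3 on Celite in benzene) to reach target 28. This fallback makes no compound outside the list (F0).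

**Further compounds**

F0 | step 11 | none | none
F1 | step 14 | (2E,5R,6E,10E,12S)-5-(tert-butyldimethylsilyloxy)-2,6,10-trimethyltetradeca-2,6,10-trien-13-yne-1,12-diol | O[C@H](C#C)/C=C(\C)CC/C=C(\C)[C@H](O[Si](C)(C)C(C)(C)C)C/C=C(\C)CO
F2 | step 14 | (3S,4E,8E,10R,12E)-10-(tert-butyldimethylsilyloxy)-14-chloro-5,9,13-trimethyltetradeca-4,8,12-trien-1-yn-3-ol | O[C@H](C#C)/C=C(\C)CC/C=C(\C)[C@H](O[Si](C)(C)C(C)(C)C)C/C=C(\C)CCl
F3 | step 14 | (1S,2E,6E,8R,10E)-8-(tert-butyldimethylsilyloxy)-3,7,11-trimethylcyclotetradeca-2,6,10-trien-13-yn-1-ol | O[C@H]1/C=C(\C)CC/C=C(\C)[C@H](O[Si](C)(C)C(C)(C)C)C/C=C(\C)CC#C1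
F4 | step 14 | (1S,2E,6E,8R,10E,13Z)-8-(tert-butyldimethylsilyloxy)-13-iodo-3,7,11-trimethylcyclotetradeca-2,6,10,13-tetraen-1-ol | O[C@H]1/C=C(\C)CC/C=C(\C)[C@H](O[Si](C)(C)C(C)(C)C)C/C=C(\C)C/C(I)=C/1
F5 | step 14 | (1S,2E,6E,8R,10E,13Z)-8-(tert-butyldimethylsilyloxy)-3,7,11-trimethyl-13-(phenylsulfonyl)cyclotetradeca-2,6,10,13-tetraen-1-ol | O[C@H]1/C=C(\C)CC/C=C(\C)[C@H](O[Si](C)(C)C(C)(C)C)C/C=C(\C)C/C(=C/1)S(=O)(=O)c1ccccc1
F6 | step 14 | 2-bromo-1-methoxyprop-2-en-1-yl mixed acetal of F5 (acetal epimers) | COC(C(Br)=C)O[C@H]1/C=C(\C)CC/C=C(\C)[C@H](O[Si](C)(C)C(C)(C)C)C/C=C(\C)C/C(=C/1)S(=O)(=O)c1ccccc1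
F0 | step 18 | none | none
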